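The 1,2-dioxane is cut at C5–C6 and O2–C3 and, in the same flask, at C2–C3. This exposes the feature the route rests on: C6 stands at the ketone level and C3 at the aldehyde level, 1,4 across the O1–O2 bridge. The ring is therefore the formal [3+3] adduct of a ketone-derived peroxycarbenium ion (C6–O1–O2) and the chiral homoenolate of 2-methylpropanal (C5–C4–C3). The key step joins three components: the silyl peroxyketal of the side-chain ketone, a chiral-pool siloxycyclopropane, then a ketene acetal attacking C3 axially. C4 is bought, C3 is relayed from it, C8 is set by catalysis, and C12 comes from citronellyl bromide. C6 is not controlled; its epimers are separated.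

Key step: step 9

Remark: atoms are numbered along the acid (C1 carboxyl; C3, C4, C5, C6 ring carbons; O2 on C3, O1 on C6; C7 to C16 side chain). Compounds 1, 2, 6, 11 and 16 are taken as catalogue compounds. No substrate element can distinguish methyl from CH2R at C6, so both C6 epimers are carried through step 9 and the (6R) epimer is isolated at 18.

Step 1
Reactants: 1 (6R)-8-bromo-2,6-dimethyloct-2-ene [(R)-citronellyl bromide]; 2 2-phenylethylmagnesium chloride
Product: 3 [(5S)-5,9-dimethyldec-8-en-1-yl]benzene
Conditions: Li2CuCl4 (3 mol%), THF, −10 → 20 °C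
Reagents that add atoms: none
Why: Copper-catalysed sp3–sp3 cross-coupling (Kumada type) of a primary bromide with a primary Grignard reagent should be clean, and the stereocentre (the later C12) is not a reacting centre.

Step 2
Reactants: 3 [(5S)-5,9-dimethyldec-8-en-1-yl]benzene
Product: 4 (4S)-4-methyl-8-phenyloctan-1-ol
Conditions: O3, CH2Cl2/MeOH, −78 °C; then NaBH4, −78 → 20 °C
Reagents that add atoms: ozone, [O-][O+]=O
Why: Ozonolysis with reductive work-up should cleave the electron-rich trisubstituted alkene much faster than the benzene ring and deliver the primary alcohol directly.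

Step 3
Reactants: 4 (4S)-4-methyl-8-phenyloctan-1-ol
Product: 5 [(5S)-8-bromo-5-methyloctyl]benzene
Conditions: CBr4, PPh3, CH2Cl2, 0 °C
Reagents that add atoms: tetrabromomethane, BrC(Br)(Br)Br
Why: Appel bromination of a primary alcohol proceeds by SN2 at the carbinol carbon and leaves the remote stereocentre untouched.

Step 4
Reactants: 5 [(5S)-8-bromo-5-methyloctyl]benzene; 6 (E)-pent-3-en-2-one
Product: 9 triethyl{[(4R,8S)-4,8-dimethyl-12-phenyldodec-2-en-2-yl]oxy}silane (either double-bond geometry), via Grignard reagent 7 (not isolated), via magnesium enolate 8 (not isolated)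
Conditions: Mg, Et2O, 35 °C; then 6, CuBr·SMe2 (5 mol%), JosiPhos ligand (6 mol%), tBuOMe, −75 °C; then Et3SiCl, Et3N, DMPU, −75 → 0 °C
Reagents that add atoms: chlorotriethylsilane, CC[Si](CC)(CC)Cl
Why: Copper-catalysed asymmetric conjugate addition of a primary alkyl Grignard reagent to an acyclic methyl enone sets C4 of 9 (the later C8) as R under catalyst control, using the enantiomer of (R)-1-[(S)-2-(diphenylphosphino)ferrocenyl]ethyldicyclohexylphosphine that directs the alkyl group to the Si face of C4 of 6 (sense to be fixed on a model Grignard reagent); the regiodefined magnesium enolate is then O-silylated.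

Step 5
Reactants: 9 triethyl{[(4R,8S)-4,8-dimethyl-12-phenyldodec-2-en-2-yl]oxy}silane
Product: 10 triethyl{[(4R,8S)-4,8-dimethyl-12-phenyl-2-(triethylsilylperoxy)dodecan-2-yl]oxy}silane (C2 epimers)
Conditions: Co(thd)2 [bis(2,2,6,6-tetramethylheptane-3,5-dionato)cobalt] (10 mol%), O2 (1 atm), Et3SiH, ClCH2CH2Cl, 20 °C
Reagents that add atoms: dioxygen, O=O; triethylsilane, CC[SiH](CC)CC
Why: In this Isayama–Mukaiyama hydroperoxysilylation the cobalt hydride gives H to C3 of the silyl enol ether, the α-silyloxy radical at C2 traps O2 and the peroxyl group is silylated, so the silyl monoperoxyketal forms regioselectively; C2 is ionised in step 9, so its configuration is of no consequence.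

Step 6
Reactants: 11 methyl (2R)-3-bromo-2-methylpropanoate
Product: 12 [(2S)-1-methoxy-2-methylcyclopropyl]oxy(trimethyl)silane (C1 epimers)
Conditions: Na (dispersion), Me3SiCl, Et2O, 35 °C
Reagents that add atoms: chlorotrimethylsilane, C[Si](C)(C)Cl
Why: Acyloin-type reductive 1,3-cyclisation of a β-bromo ester with silyl trapping gives the cyclopropanone methyl silyl ketal; the α-stereocentre (the later C4) is not a reacting centre and should be retained because the alkoxide is silylated as it forms.

Step 7
Reactants: 12 [(2S)-1-methoxy-2-methylcyclopropyl]oxy(trimethyl)silane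
Product: 14 (2S)-2-methylcyclopropan-1-ol (C1 epimers; kept as an ether solution), via hemiacetal 13 (not isolated)
Conditions: MeOH, 20 °C, then evaporation; LiAlH4, Et2O, −20 → 0 °C
Reagents that add atoms: none
Why: Methanolysis frees the cyclopropanone hemiacetal, whose alkoxide collapses to 2-methylcyclopropanone and is reduced at once by hydride; C2 is retained and the C1 mixture is irrelevant because C1 becomes trigonal in step 9.

Step 8
Reactants: 14 (2S)-2-methylcyclopropan-1-ol
Product: 15 tert-butyl(dimethyl){[(2S)-2-methylcyclopropyl]oxy}silane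
Conditions: TBSCl, imidazole, DMF, 20 °C
Reagents that add atoms: tert-butylchlorodimethylsilane, CC(C)(C)[Si](C)(C)Cl
Why: Standard silylation of a secondary alcohol; the bulky silyl group is chosen so that the O-silyl oxocarbenium ion of step 9 is captured by the peroxide before it loses silicon.

Step 9
Reactants: 10 triethyl{[(4R,8S)-4,8-dimethyl-12-phenyl-2-(triethylsilylperoxy)dodecan-2-yl]oxy}silane; 15 tert-butyl(dimethyl){[(2S)-2-methylcyclopropyl]oxy}silane; 16 tert-butyl[(1-methoxyethenyl)oxy]dimethylsilane
Product: 18 methyl 2-{(3S,4S,6R)-4,6-dimethyl-6-[(2R,6S)-2,6-dimethyl-10-phenyldecyl]-1,2-dioxan-3-yl}acetate, via 3-silyloxy-1,2-dioxane 17 (not isolated)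
Conditions: 10 and 15 (1.5 equiv), TMSOTf (0.3 equiv), 2,6-di-tert-butyl-4-methylpyridine (0.1 equiv), CH2Cl2, −78 °C; then 16 (3 equiv), −78 → −40 °C
Reagents that add atoms: none
Why: Proposed new method: the silyl triflate ionises 10 to the open-chain peroxycarbenium ion, the CH2 carbon of the siloxycyclopropane attacks C6 with cleavage of the C1–C3 cyclopropane bond (homo-Mukaiyama addition, forming C5–C6), and the resulting O-silyl oxocarbenium ion at C3 is captured by the silylperoxy oxygen with loss of Et3Si+ (forming O2–C3); the closest known reactions are the annulation of peroxycarbenium ions with alkenes to 1,2-dioxolanes and the intramolecular addition of cyclopropyl silyl ethers to oxocarbenium ions, of which this is the intermolecular, ring-homologous combination. The 1,2-dioxane ring is closed by this O2→C3 attack in 6-exo-trig mode, after the intermolecular C5–C6 bond. C4 is carried unchanged from 15; the anomeric centre C3 of 17 does not matter because the same flask ionises it to the cyclic peroxycarbenium ion, which 16 should attack axially through a chair-like transition state with the C4 methyl pseudo-equatorial (the other half-chair would place the C4 methyl and a C6 substituent syn-diaxial), giving the 3,4-cis (3S) ester. C6 is formed on an open-chain cation whose faces differ only in methyl versus CH2R, so no substrate control is expected, both C6 epimers should form, and the (6R) epimer is separated by chromatography at 18. The step needs attack at the unsubstituted cyclopropane carbon (secured by sterics), ring closure faster than silyl loss (secured by the tert-butyldimethylsilyl group) and a promoter that does not metallate the cyclopropane (a silyl triflate, not SnCl4 or TiCl4).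

Step 10
Reactants: 18 methyl 2-{(3S,4S,6R)-4,6-dimethyl-6-[(2R,6S)-2,6-dimethyl-10-phenyldecyl]-1,2-dioxan-3-yl}acetate
Product: 19 2-{(3S,4S,6R)-4,6-dimethyl-6-[(2R,6S)-2,6-dimethyl-10-phenyldecyl]-1,2-dioxan-3-yl}acetic acid
Conditions: LiOH·H2O, THF/H2O, 0 → 20 °C; then 1 M HCl to pH 3
Reagents that add atoms: lithium hydroxide, [Li+].[OH-]
Why: Saponification of a methyl ester with LiOH at low temperature should leave the dialkyl peroxide intact, as in related 1,2-dioxane-3-acetates, and no stereocentre is a reacting centre.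

Compound list
1 | (6R)-8-bromo-2,6-dimethyloct-2-ene | C[C@H](CCC=C(C)C)CCBr | starting material
2 | 2-phenylethylmagnesium chloride | Cl[Mg]CCc1ccccc1 | starting material
3 | [(5S)-5,9-dimethyldec-8-en-1-yl]benzene | C[C@@H](CCCCc1ccccc1)CCC=C(C)C | intermediate
4 | (4S)-4-methyl-8-phenyloctan-1-ol | C[C@@H](CCCCc1ccccc1)CCCO | intermediate
5 | [(5S)-8-bromo-5-methyloctyl]benzene | C[C@@H](CCCCc1ccccc1)CCCBr | intermediate
6 | (E)-pent-3-en-2-one | C/C=C/C(C)=O | starting material
7 | bromido[(4S)-4-methyl-8-phenyloctyl]magnesium | C[C@@H](CCCCc1ccccc1)CCC[Mg]Br | intermediate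
8 | bromomagnesium (4R,8S)-4,8-dimethyl-12-phenyldodec-2-en-2-olate | C[C@@H](CCCCc1ccccc1)CCC[C@@H](C)C=C(C)O[Mg]Br | intermediate
9 | triethyl{[(4R,8S)-4,8-dimethyl-12-phenyldodec-2-en-2-yl]oxy}silane | C[C@@H](CCCCc1ccccc1)CCC[C@@H](C)C=C(C)O[Si](CC)(CC)CC | intermediate
10 | triethyl{[(4R,8S)-4,8-dimethyl-12-phenyl-2-(triethylsilylperoxy)dodecan-2-yl]oxy}silane | C[C@@H](CCCCc1ccccc1)CCC[C@@H](C)CC(C)(O[Si](CC)(CC)CC)OO[Si](CC)(CC)CC | intermediate
11 | methyl (2R)-3-bromo-2-methylpropanoate | COC(=O)[C@@H](C)CBr | starting material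
12 | [(2S)-1-methoxy-2-methylcyclopropyl]oxy(trimethyl)silane | C[C@H]1CC1(OC)O[Si](C)(C)C | intermediate
13 | (2S)-1-methoxy-2-methylcyclopropan-1-ol | C[C@H]1CC1(O)OC | intermediate
14 | (2S)-2-methylcyclopropan-1-ol | C[C@H]1CC1O | intermediate
15 | tert-butyl(dimethyl){[(2S)-2-methylcyclopropyl]oxy}silane | C[C@H]1CC1O[Si](C)(C)C(C)(C)C | intermediate
16 | tert-butyl[(1-methoxyethenyl)oxy]dimethylsilane | C=C(OC)O[Si](C)(C)C(C)(C)C | starting material
17 | tert-butyl({(4S,6R)-4,6-dimethyl-6-[(2R,6S)-2,6-dimethyl-10-phenyldecyl]-1,2-dioxan-3-yl}oxy)dimethylsilane | C[C@@H](CCCCc1ccccc1)CCC[C@@H](C)C[C@]1(C)C[C@H](C)C(O[Si](C)(C)C(C)(C)C)OO1 | intermediate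
18 | methyl 2-{(3S,4S,6R)-4,6-dimethyl-6-[(2R,6S)-2,6-dimethyl-10-phenyldecyl]-1,2-dioxan-3-yl}acetate | C[C@@H](CCCCc1ccccc1)CCC[C@@H](C)C[C@]1(C)C[C@H](C)[C@H](CC(=O)OC)OO1 | intermediate
19 | 2-{(3S,4S,6R)-4,6-dimethyl-6-[(2R,6S)-2,6-dimethyl-10-phenyldecyl]-1,2-dioxan-3-yl}acetic acid | C[C@@H](CCCCc1ccccc1)CCC[C@@H](C)C[C@]1(C)C[C@H](C)[C@H](CC(=O)O)OO1 | target

Total step count: 10. Longest linear sequence: 7 (steps 1 to 5, 9 and 10); the cyclopropane branch (steps 6 to 8) joins at step 9.

Steps most likely to fail

Step 9. Two processes threaten it. The siloxycyclopropane may fail to intercept the peroxycarbenium ion, so that fragmentation of the peroxyketal or triflate-induced opening of the cyclopropane wins. Facial selection at C6 is also absent, which halves the useful material. The fallback uses known chemistry only, sets out from 9 and 12 and comes back at 18: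
- Mild methanolysis of 9 (K2CO3, MeOH) should give (4R,8S)-4,8-dimethyl-12-phenyldodecan-2-one F1.
- TiCl4 should open 12 to the titanium homoenolate trichloro[(2R)-3-methoxy-2-methyl-3-oxopropyl]titanium F2.
- After addition of Ti(OiPr)4, F2 should add to the ketone F1 and lactonise to (3S)-3,5-dimethyl-5-[(2R,6S)-2,6-dimethyl-10-phenyldecyl]oxolan-2-one F3 (C5 epimers).
- DIBAL-H at −78 °C should give the lactol (3S)-3,5-dimethyl-5-[(2R,6S)-2,6-dimethyl-10-phenyldecyl]oxolan-2-ol F4.
- Wittig reaction with Ph3P=CHCO2Me should give methyl (2E,4S,8R,12S)-6-hydroxy-4,6,8,12-tetramethyl-16-phenylhexadec-2-enoate F5.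
- Acid-catalysed perhydrolysis of the tertiary alcohol (ethereal H2O2, catalytic H2SO4) should give methyl (2E,4S,8R,12S)-6-hydroperoxy-4,6,8,12-tetramethyl-16-phenylhexadec-2-enoate F6.
- Et2NH in CF3CH2OH should close F6 by 6-exo peroxy-Michael addition to 18, with its C3 and C6 isomers separated as in the main route.

Step 4. The small β-methyl enone may give insufficient enantiofacial discrimination with the long-chain Grignard reagent, and the magnesium enolate may silylate incompletely on oxygen. The fallback changes which partner carries the chain; it sets out from the Grignard reagent 7 and comes back at the enolate 8 (then 9):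
- Formylation of 7 with DMF should give (5S)-5-methyl-9-phenylnonanal F7.
- Wittig reaction with Ph3P=CHC(O)CH3 should give (3E,8S)-8-methyl-12-phenyldodec-3-en-2-one F8.
- Copper/JosiPhos-catalysed addition of MeMgBr to F8 (small nucleophile on a chain-bearing enone) should give 8 with the ligand enantiomer that leads to 4R; 8 is silylated as before.

Step 5. The cobalt hydride may over-reduce the silyl peroxide, or the silyl monoperoxyketal may be lost on purification. The fallback builds the peroxycarbenium precursor by ozonolysis; it sets out from 9 and comes back at 17: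
- The ketone F1, described in the fallback for step 9, is obtained from 9.
- Wittig methylenation (Ph3P=CH2) should give [(5S,9R)-5,9,11-trimethyldodec-11-en-1-yl]benzene F9.
- Ozonolysis in MeOH/CH2Cl2 at −78 °C should give (4R,8S)-2-hydroperoxy-2-methoxy-4,8-dimethyl-12-phenyldodecane F10.
- Silylation (Et3SiCl, imidazole) should give triethyl{[(4R,8S)-2-methoxy-4,8-dimethyl-12-phenyldodecan-2-yl]peroxy}silane F11.
- F11 replaces 10 in step 9 and should give the same peroxycarbenium ion and hence 17.

Further compounds
F1 | step 9 | (4R,8S)-4,8-dimethyl-12-phenyldodecan-2-one | C[C@@H](CCCCc1ccccc1)CCC[C@@H](C)CC(C)=O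
F2 | step 9 | trichloro[(2R)-3-methoxy-2-methyl-3-oxopropyl]titanium | COC(=O)[C@@H](C)C[Ti](Cl)(Cl)Cl
F3 | step 9 | (3S)-3,5-dimethyl-5-[(2R,6S)-2,6-dimethyl-10-phenyldecyl]oxolan-2-one | C[C@@H](CCCCc1ccccc1)CCC[C@@H](C)CC1(C)C[C@H](C)C(=O)O1
F4 | step 9 | (3S)-3,5-dimethyl-5-[(2R,6S)-2,6-dimethyl-10-phenyldecyl]oxolan-2-ol | C[C@@H](CCCCc1ccccc1)CCC[C@@H](C)CC1(C)C[C@H](C)C(O)O1
F5 | step 9 | methyl (2E,4S,8R,12S)-6-hydroxy-4,6,8,12-tetramethyl-16-phenylhexadec-2-enoate | C[C@@H](CCCCc1ccccc1)CCC[C@@H](C)CC(C)(O)C[C@H](C)/C=C/C(=O)OC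
F6 | step 9 | methyl (2E,4S,8R,12S)-6-hydroperoxy-4,6,8,12-tetramethyl-16-phenylhexadec-2-enoate | C[C@@H](CCCCc1ccccc1)CCC[C@@H](C)CC(C)(OO)C[C@H](C)/C=C/C(=O)OC
F7 | step 4 | (5S)-5-methyl-9-phenylnonanal | C[C@@H](CCCCc1ccccc1)CCCC=O
F8 | step 4 | (3E,8S)-8-methyl-12-phenyldodec-3-en-2-one | C[C@@H](CCCCc1ccccc1)CCC/C=C/C(C)=O
F9 | step 5 | [(5S,9R)-5,9,11-trimethyldodec-11-en-1-yl]benzene | C[C@@H](CCCCc1ccccc1)CCC[C@@H](C)CC(C)=C
F10 | step 5 | (4R,8S)-2-hydroperoxy-2-methoxy-4,8-dimethyl-12-phenyldodecane | C[C@@H](CCCCc1ccccc1)CCC[C@@H](C)CC(C)(OC)OO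
F11 | step 5 | triethyl{[(4R,8S)-2-methoxy-4,8-dimethyl-12-phenyldodecan-2-yl]peroxy}silane | C[C@@H](CCCCc1ccccc1)CCC[C@@H](C)CC(C)(OC)OO[Si](CC)(CC)CC
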